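**Retrosynthetic overview**
1. Ring A (benzo ring) comes intact from paeonol and ring C (trimethoxyphenyl) from 3,4,5-trimethoxybenzyl chloride; ring B (the dihydrofuran) is the only ring formed in the route.
2. Target 10 ⇐ trans bromide 8 by a final Suzuki–Miyaura propenylation at C5, so the E-alkene never meets carbene or acid chemistry.
3. trans-8 ⇐ cis-7 by acid epimerisation at C2 (reversible O1–C2 ionisation), with C3 untouched.
4. cis-7 ⇐ achiral hydrazone 5: ring B is closed by forming C2–C3 through enantioselective intramolecular C–H insertion of an aryl/methyl rhodium carbene. The enabling feature is that C2 is both alpha to O1 and benzylic to ring C, and lies 1,5 to C3, which is the acetyl carbon of an ortho-oxygenated acetophenone; paeonol already holds C3, its methyl, C3a, C7a, O1 and the C6 methoxy group.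
5. 5 ⇐ paeonol 1 + NBS (C5–Br) + benzyl chloride 3 (C2 and ring C) + hydrazine.

Key step: step 4

Assumption: the sense of induction of the chiral dirhodium carboxylates (Rh2(R-PTAD)4 in step 4, Rh2(S-PTTL)4 in the fallback to step 4) is assigned by analogy; both antipodes of each catalyst are available and the one that gives the drawn configuration is used.

**Step 1**
Reactants: 1 paeonol, 1-(2-hydroxy-4-methoxyphenyl)ethan-1-one
Product: 2 1-(5-bromo-2-hydroxy-4-methoxyphenyl)ethan-1-one
Conditions: NBS (1.05 equiv), MeCN, 0 °C to rt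
Reagents that add atoms: N-bromosuccinimide, O=C1CCC(=O)N1Br
Why: Electrophilic aromatic bromination should go to C5, which is para to the free phenol, ortho to the methoxy group and unhindered, whereas C3 is flanked by two oxygen substituents and C6 is deactivated by the acetyl group; no stereocentre is formed.

**Step 2**
Reactants: 2 1-(5-bromo-2-hydroxy-4-methoxyphenyl)ethan-1-one; 3 3,4,5-trimethoxybenzyl chloride
Product: 4 1-{5-bromo-4-methoxy-2-[(3,4,5-trimethoxybenzyl)oxy]phenyl}ethan-1-one
Conditions: K2CO3 (2 equiv), DMF, 60 °C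
Reagents that add atoms: none
Why: Williamson ether synthesis (SN2 of the potassium phenoxide on a primary benzylic chloride) installs the O–CH2–aryl unit whose methylene becomes C2; no stereocentre is formed.

**Step 3**
Reactants: 4 1-{5-bromo-4-methoxy-2-[(3,4,5-trimethoxybenzyl)oxy]phenyl}ethan-1-one
Product: 5 (E)-{1-[5-bromo-4-methoxy-2-((3,4,5-trimethoxybenzyl)oxy)phenyl]ethylidene}hydrazine
Conditions: N2H4·H2O (10 equiv), AcOH (cat.), EtOH, 80 °C
Reagents that add atoms: hydrazine monohydrate, NN.O
Why: Hydrazone formation by condensation of the ketone with excess hydrazine, the excess suppressing azine formation; the C=N geometry is lost in the next step and no stereocentre is formed.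

**Step 4**
Reactants: 5 (E)-{1-[5-bromo-4-methoxy-2-((3,4,5-trimethoxybenzyl)oxy)phenyl]ethylidene}hydrazine
Product: 7 cis-(2S,3R)-5-bromo-6-methoxy-3-methyl-2-(3,4,5-trimethoxyphenyl)-2,3-dihydro-1-benzofuran, via diazoalkane 6 (not isolated)
Conditions: MnO2 (8 equiv), CH2Cl2, 0 °C; cold filtration through Celite; filtrate added slowly to Rh2(R-PTAD)4 (dirhodium tetrakis[(R)-N-phthaloyl-(1-adamantyl)glycinate], 1 mol%), CH2Cl2, −20 °C to rt
Reagents that add atoms: none
Why: MnO2 dehydrogenates the hydrazone to the aryl methyl diazoalkane 6, which loses N2 at the dirhodium core to give a donor/donor (aryl/alkyl) rhodium carbene at the former acetyl carbon, and this carbene inserts into one of the two enantiotopic O–CH2–aryl hydrogens through a hydride-transfer-like transition state that forms C2–C3. The closest known reaction type is the enantioselective intramolecular C–H insertion of donor/donor rhodium carbenes, generated from hydrazones with MnO2, into benzylic ether C–H bonds to give cis-2,3-disubstituted benzodihydrofurans, a class that has been extended to aryl/alkyl carbenes in related benzo-fused ether ring closures. Ring B is closed in a 1,5-insertion (five-membered) mode with C3a–C7a of ring A as the tether. C3 is set by the carbene face that the chiral carboxylate pocket leaves open (catalyst control) and C2 by which methylene hydrogen is delivered, the compact transition state placing aryl and methyl cis. The step needs 1,5-insertion to outrun the 1,2-hydride shift from the methyl group (to a vinylarene) and azine formation, which the hydridic, doubly activated C–H bond, the low electrophilicity of the donor/donor carbene, low temperature and slow addition should secure, while the alkene-free bromide excludes cyclopropanation and dipolar cycloaddition. Any trans isomer formed with the same C3 configuration converges with the cis isomer in step 5.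

**Step 5**
Reactants: 7 cis-(2S,3R)-5-bromo-6-methoxy-3-methyl-2-(3,4,5-trimethoxyphenyl)-2,3-dihydro-1-benzofuran
Product: 8 trans-(2R,3R)-5-bromo-6-methoxy-3-methyl-2-(3,4,5-trimethoxyphenyl)-2,3-dihydro-1-benzofuran
Conditions: CF3CO2H (5 equiv), CH2Cl2, 0 °C to rt, until the cis/trans composition no longer changes; aq. NaHCO3
Reagents that add atoms: none
Why: Brønsted-acid-mediated epimerisation of a benzylic aryl ether centre, in which reversible heterolysis of O1–C2 gives a cation stabilised by the 3,4,5-trimethoxyphenyl ring that the tethered phenol recaptures on either face, so C2 equilibrates from S to R toward the more stable trans isomer (aryl and methyl anti) while C3 takes no part in the bond breaking and stays R.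

**Step 6**
Reactants: 8 trans-(2R,3R)-5-bromo-6-methoxy-3-methyl-2-(3,4,5-trimethoxyphenyl)-2,3-dihydro-1-benzofuran; 9 (E)-4,4,5,5-tetramethyl-2-(prop-1-en-1-yl)-1,3,2-dioxaborolane
Product: 10 (2R,3R)-6-methoxy-3-methyl-5-[(E)-prop-1-en-1-yl]-2-(3,4,5-trimethoxyphenyl)-2,3-dihydro-1-benzofuran
Conditions: Pd(dppf)Cl2·CH2Cl2 (5 mol%; dppf = 1,1'-bis(diphenylphosphino)ferrocene), K2CO3 (3 equiv), 1,4-dioxane/H2O, 85 °C
Reagents that add atoms: none
Why: Suzuki–Miyaura coupling, in which oxidative addition of the aryl bromide, transmetalation of the alkenylboronate with retention of the E geometry and reductive elimination proceed under basic conditions that touch neither C2 nor C3.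

**Compound list**
1 | paeonol, 1-(2-hydroxy-4-methoxyphenyl)ethan-1-one | CC(=O)c1ccc(OC)cc1O | starting material
2 | 1-(5-bromo-2-hydroxy-4-methoxyphenyl)ethan-1-one | CC(=O)c1cc(Br)c(OC)cc1O | intermediate
3 | 3,4,5-trimethoxybenzyl chloride, 5-(chloromethyl)-1,2,3-trimethoxybenzene | COc1cc(CCl)cc(OC)c1OC | starting material
4 | 1-{5-bromo-4-methoxy-2-[(3,4,5-trimethoxybenzyl)oxy]phenyl}ethan-1-one | CC(=O)c1cc(Br)c(OC)cc1OCc1cc(OC)c(OC)c(OC)c1 | intermediate
5 | (E)-{1-[5-bromo-4-methoxy-2-((3,4,5-trimethoxybenzyl)oxy)phenyl]ethylidene}hydrazine | C/C(=N\N)c1cc(Br)c(OC)cc1OCc1cc(OC)c(OC)c(OC)c1 | intermediate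
6 | 1-bromo-5-(1-diazoethyl)-2-methoxy-4-[(3,4,5-trimethoxybenzyl)oxy]benzene | CC(=[N+]=[N-])c1cc(Br)c(OC)cc1OCc1cc(OC)c(OC)c(OC)c1 | intermediate
7 | cis-(2S,3R)-5-bromo-6-methoxy-3-methyl-2-(3,4,5-trimethoxyphenyl)-2,3-dihydro-1-benzofuran | Brc1cc2c(cc1OC)O[C@H](c1cc(OC)c(OC)c(OC)c1)[C@@H]2C | intermediate
8 | trans-(2R,3R)-5-bromo-6-methoxy-3-methyl-2-(3,4,5-trimethoxyphenyl)-2,3-dihydro-1-benzofuran | Brc1cc2c(cc1OC)O[C@@H](c1cc(OC)c(OC)c(OC)c1)[C@@H]2C | intermediate
9 | (E)-4,4,5,5-tetramethyl-2-(prop-1-en-1-yl)-1,3,2-dioxaborolane | C/C=C/B1OC(C)(C)C(C)(C)O1 | starting material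
10 | (2R,3R)-6-methoxy-3-methyl-5-[(E)-prop-1-en-1-yl]-2-(3,4,5-trimethoxyphenyl)-2,3-dihydro-1-benzofuran | C/C=C/c1cc2c(cc1OC)O[C@@H](c1cc(OC)c(OC)c(OC)c1)[C@@H]2C | target

**Total step count:** 6. **Longest linear sequence:** 6 steps (from paeonol 1).

**Steps most likely to fail**

Step 4. The methyl-substituted carbene may undergo 1,2-hydride migration, or the diazoalkane may dimerise to the azine, faster than insertion; enantiofacial discrimination may also be poor for the small methyl group. The fallback replaces the methyl group by an ester, which gives a donor/acceptor carbene without a beta hydrogen and makes C3 base-epimerisable. It sets out from 4 and comes back at 8, so it replaces steps 4 and 5. Oxidative 1,2-aryl migration of the aryl methyl ketone 4 (thallium trinitrate, Tl(NO3)3·3H2O, in HC(OMe)3/MeOH at rt) should give methyl 2-{5-bromo-4-methoxy-2-[(3,4,5-trimethoxybenzyl)oxy]phenyl}acetate F1. Regitz diazo transfer (p-acetamidobenzenesulfonyl azide, DBU, MeCN) should give methyl 2-diazo-2-{5-bromo-4-methoxy-2-[(3,4,5-trimethoxybenzyl)oxy]phenyl}acetate F2. Intramolecular C–H insertion with Rh2(S-PTTL)4 (dirhodium tetrakis[N-phthaloyl-(S)-tert-leucinate], toluene, −60 °C) should give the cis ester methyl (2R,3S)-5-bromo-6-methoxy-2-(3,4,5-trimethoxyphenyl)-2,3-dihydro-1-benzofuran-3-carboxylate F3, with C2 fixed by the catalyst. NaOMe in MeOH should epimerise C3 through the ester enolate to the trans ester methyl (2R,3R)-5-bromo-6-methoxy-2-(3,4,5-trimethoxyphenyl)-2,3-dihydro-1-benzofuran-3-carboxylate F4. LiBH4 in THF should reduce it to [(2R,3S)-5-bromo-6-methoxy-2-(3,4,5-trimethoxyphenyl)-2,3-dihydro-1-benzofuran-3-yl]methanol F5. TsCl in pyridine should give [(2R,3S)-5-bromo-6-methoxy-2-(3,4,5-trimethoxyphenyl)-2,3-dihydro-1-benzofuran-3-yl]methyl 4-methylbenzenesulfonate F6. LiEt3BH in THF at 0 °C should displace the sulfonate by hydride to give 8, and step 6 follows.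

Step 5. In the ring-opened benzylic cation, loss of the C3 proton or a 1,2-hydride shift from C3 may compete with reclosure, which would erode the C3 configuration or drain material to ring-opened alkenes; equilibration may also stop short. The fallback changes the mechanism from C–O heterolysis to reversible hydrogen-atom abstraction at C2, which never breaks the ring. It sets out from 7 and comes back at 8. Irradiation of 7 with 4CzIPN (2 mol%), quinuclidine (10 mol%) and 1-adamantanethiol (20 mol%) in MeCN under blue LEDs should let the electrophilic aminium radical abstract the hydridic C2–H (alpha to O1 and benzylic), with the thiol returning hydrogen to either face until the trans isomer 8 dominates. C3–H, beta to oxygen, is polarity-mismatched for this abstraction. No new compound arises (entry F0).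

Step 6. The alkenylboronate may protodeboronate or partly isomerise from E to Z before transmetalation, and oxidative addition to the electron-rich, ortho-methoxylated aryl bromide may be slow. The fallback builds the propenyl group from a C1 and a C2 unit instead of coupling it whole. It sets out from 8 and comes back at 10. Bromine–lithium exchange (n-BuLi, THF, −78 °C) and quenching with DMF should give (2R,3R)-6-methoxy-3-methyl-2-(3,4,5-trimethoxyphenyl)-2,3-dihydro-1-benzofuran-5-carbaldehyde F7. Takai–Utimoto ethylidenation (CrCl2, CH3CHI2, THF, rt) should then deliver the E-propenyl group of 10 with the E selectivity typical of aromatic aldehydes.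

**Further compounds**
F1 | step 4 | methyl 2-{5-bromo-4-methoxy-2-[(3,4,5-trimethoxybenzyl)oxy]phenyl}acetate | COC(=O)Cc1cc(Br)c(OC)cc1OCc1cc(OC)c(OC)c(OC)c1
F2 | step 4 | methyl 2-diazo-2-{5-bromo-4-methoxy-2-[(3,4,5-trimethoxybenzyl)oxy]phenyl}acetate | COC(=O)C(=[N+]=[N-])c1cc(Br)c(OC)cc1OCc1cc(OC)c(OC)c(OC)c1
F3 | step 4 | methyl (2R,3S)-5-bromo-6-methoxy-2-(3,4,5-trimethoxyphenyl)-2,3-dihydro-1-benzofuran-3-carboxylate (cis) | Brc1cc2c(cc1OC)O[C@@H](c1cc(OC)c(OC)c(OC)c1)[C@H]2C(=O)OC
F4 | step 4 | methyl (2R,3R)-5-bromo-6-methoxy-2-(3,4,5-trimethoxyphenyl)-2,3-dihydro-1-benzofuran-3-carboxylate (trans) | Brc1cc2c(cc1OC)O[C@@H](c1cc(OC)c(OC)c(OC)c1)[C@@H]2C(=O)OC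
F5 | step 4 | [(2R,3S)-5-bromo-6-methoxy-2-(3,4,5-trimethoxyphenyl)-2,3-dihydro-1-benzofuran-3-yl]methanol (trans) | Brc1cc2c(cc1OC)O[C@@H](c1cc(OC)c(OC)c(OC)c1)[C@@H]2CO
F6 | step 4 | [(2R,3S)-5-bromo-6-methoxy-2-(3,4,5-trimethoxyphenyl)-2,3-dihydro-1-benzofuran-3-yl]methyl 4-methylbenzenesulfonate (trans) | Brc1cc2c(cc1OC)O[C@@H](c1cc(OC)c(OC)c(OC)c1)[C@@H]2COS(=O)(=O)c1ccc(C)cc1
F0 | step 5 | none | none
F7 | step 6 | (2R,3R)-6-methoxy-3-methyl-2-(3,4,5-trimethoxyphenyl)-2,3-dihydro-1-benzofuran-5-carbaldehyde | O=Cc1cc2c(cc1OC)O[C@@H](c1cc(OC)c(OC)c(OC)c1)[C@@H]2C
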